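## Retrosynthetic overview

1. Ring numbering used throughout: C1 (O‑tiglate, next to C2H=), C2=C3 (C3 carries C7H2OH), C4 (O‑tiglate), C5 (OAc), C6 (iPr). The target is (1S,4S,5R,6S), with O1/iPr cis, iPr/O5 trans and O5/O4 cis.
2. Endgame: O7 desilylation ⇐ tigloylation of O1 and O4 ⇐ stannylene‑directed acetylation of O5 ⇐ cyclohexene triol.
3. Key disconnection C4–C5: SmI2 ketyl (pinacol) coupling of two aldehyde carbons, which closes the only carbocycle and sets the cis‑4,5‑diol in one step.
4. C1–C6: L‑proline anti cross‑aldol of isovaleraldehyde with the Z‑enedial made by oxidative opening of silylated 3‑furanmethanol (all ten skeletal carbons from two C5 pieces).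
5. Ring order: a dihydrofuran lactol forms spontaneously after the aldol and serves only as a masked aldehyde; the cyclohexene ring is then formed in the pinacol step.

## Route

Step 1
Reactants: 1 furan-3-ylmethanol
Product: 2 tert-butyl(furan-3-ylmethoxy)dimethylsilane
Conditions: TBSCl (1.1 equiv), imidazole (1.5 equiv), CH2Cl2, 0 °C → rt
Reagents that add atoms: tert-butyldimethylsilyl chloride, CC(C)(C)[Si](C)(C)Cl
Why: Imidazole-promoted silyl ether formation on a primary alcohol masks O7 until the last step; no stereocentre is involved.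

Step 2
Reactants: 2 tert-butyl(furan-3-ylmethoxy)dimethylsilane
Product: 3 (2Z)-2-({[tert-butyl(dimethyl)silyl]oxy}methyl)but-2-enedial
Conditions: dimethyldioxirane (1.05 equiv, ca. 0.08 M in acetone), −78 → 0 °C, 30 min; volatiles removed at 0 °C, used at once
Reagents that add atoms: dimethyldioxirane, CC1(C)OO1
Why: Dioxirane oxidation of a 2,5-unsubstituted furan is the known oxidative ring opening to a cis-2-ene-1,4-dial; the furan ring dictates the Z geometry that places C1 and C4 on the same side of C2=C3, and acetone is the only by-product.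

Step 3
Reactants: 3 (2Z)-2-({[tert-butyl(dimethyl)silyl]oxy}methyl)but-2-enedial; 4 isovaleraldehyde (3-methylbutanal)
Product: 6 (2S)-2-[(2S)-4-({[tert-butyl(dimethyl)silyl]oxy}methyl)-5-hydroxy-2,5-dihydrofuran-2-yl]-3-methylbutanal (lactol; both anomers), via open-chain hydroxy dialdehyde 5 (not isolated)
Conditions: L-proline (20 mol%), DMF, 4 °C, 4 (1.5 equiv) added by syringe pump over 20 h; cold pH 7 phosphate buffer/Et2O work-up, rapid filtration through Et3N-deactivated silica, used directly
Reagents that add atoms: none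
Why: Proline enamine cross-aldol (List–Houk transition state): the E-enamine of 4 adds to the Re face of the less hindered, α-non-enolisable C1 aldehyde of 3, which sets the anti pair C6 (S) and C1 (S) in the sense known for L-proline aldehyde cross-aldols, and the new cis γ-hydroxy enal closes at once to lactol 6, which masks the second aldehyde against a second aldol and against Z/E isomerisation.

Step 4
Reactants: 6 (2S)-2-[(2S)-4-({[tert-butyl(dimethyl)silyl]oxy}methyl)-5-hydroxy-2,5-dihydrofuran-2-yl]-3-methylbutanal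
Product: 7 (1S,2R,3S,4S)-6-({[tert-butyl(dimethyl)silyl]oxy}methyl)-3-(propan-2-yl)cyclohex-5-ene-1,2,4-triol
Conditions: SmI2 (3 equiv, 0.1 M in THF), THF, −78 → 0 °C, 6 added over 1 h (final 0.01 M), no added proton source; sat. aq. NaHCO3/Na2S2O3 work-up
Reagents that add atoms: none
Why: Proposed new method: lactol 6 reacts through its open-chain tautomer, the hydroxy dialdehyde already numbered 5, with which it is in ring–chain equilibrium, and single-electron transfer from SmI2 turns one carbonyl carbon into a nucleophilic ketyl (reversed carbonyl polarity) that adds to the second, samarium-bound aldehyde, so that C4 and C5, both electrophilic carbonyl carbons, are joined in a 6-membered closure (key step); the closest known reaction is the SmI2 pinacol cyclisation of 1,6-dialdehydes to cis-cyclohexane-1,2-diols (new here is that one aldehyde is a lactol-masked Z-enal); the diolate bridged by trivalent samarium enforces the cis 4,5-diol, and it forms on the ring face opposite to O1 and the isopropyl group, so that O5 is equatorial (trans to iPr) and O4 pseudoaxial (no allylic 1,2-strain against the CH2OTBS group).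

Step 5
Reactants: 7 (1S,2R,3S,4S)-6-({[tert-butyl(dimethyl)silyl]oxy}methyl)-3-(propan-2-yl)cyclohex-5-ene-1,2,4-triol
Product: 9 (1R,2S,5S,6S)-3-({[tert-butyl(dimethyl)silyl]oxy}methyl)-2,5-dihydroxy-6-(propan-2-yl)cyclohex-3-en-1-yl acetate, via dibutylstannylene acetal 8 (not isolated)
Conditions: Bu2SnO (1.05 equiv), MeOH, reflux, 2 h, evaporate; then AcCl (1.0 equiv), CH2Cl2, −10 → 0 °C
Reagents that add atoms: acetyl chloride, CC(Cl)=O
Why: Regioselective stannylene acylation: the dibutylstannylene acetal forms on the cis-1,2-diol and activates its equatorial oxygen (O5), so acetyl chloride gives the 5-acetate while the unactivated O1–H and the pseudoaxial O4–H stay free; no stereocentre changes.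

Step 6
Reactants: 9 (1R,2S,5S,6S)-3-({[tert-butyl(dimethyl)silyl]oxy}methyl)-2,5-dihydroxy-6-(propan-2-yl)cyclohex-3-en-1-yl acetate
Product: 10 (1S,4S,5R,6S)-5-(acetyloxy)-3-({[tert-butyl(dimethyl)silyl]oxy}methyl)-6-(propan-2-yl)cyclohex-2-ene-1,4-diyl bis[(2E)-2-methylbut-2-enoate]
Conditions: tigloyl chloride (4 equiv), pyridine, 4-(dimethylamino)pyridine (0.2 equiv), CH2Cl2, 0 °C → rt
Reagents that add atoms: tigloyl chloride [(2E)-2-methylbut-2-enoyl chloride], C/C=C(\C)C(Cl)=O
Why: Nucleophile-catalysed esterification of both remaining allylic hydroxyls (O1 and O4) with excess acid chloride outruns acetyl migration; the E (tiglate) geometry is the thermodynamic one and no ring stereocentre is touched.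

Step 7
Reactants: 10 (1S,4S,5R,6S)-5-(acetyloxy)-3-({[tert-butyl(dimethyl)silyl]oxy}methyl)-6-(propan-2-yl)cyclohex-2-ene-1,4-diyl bis[(2E)-2-methylbut-2-enoate]
Product: 11 (1S,4S,5R,6S)-5-(acetyloxy)-3-(hydroxymethyl)-6-(propan-2-yl)cyclohex-2-ene-1,4-diyl bis[(2E)-2-methylbut-2-enoate] (target)
Conditions: HF·pyridine, pyridine, THF, 0 °C → rt
Reagents that add atoms: none
Why: Fluoride cleavage of the primary silyl ether under buffered, mildly acidic conditions leaves the three esters in place and avoids base-induced acyl migration to the freed O7–H.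

## Compound list

1 | furan-3-ylmethanol | OCc1ccoc1 | starting material
2 | tert-butyl(furan-3-ylmethoxy)dimethylsilane | CC(C)(C)[Si](C)(C)OCc1ccoc1 | intermediate
3 | (2Z)-2-({[tert-butyl(dimethyl)silyl]oxy}methyl)but-2-enedial | O=C/C=C(/CO[Si](C)(C)C(C)(C)C)C=O | intermediate
4 | isovaleraldehyde (3-methylbutanal) | CC(C)CC=O | starting material
5 | (2Z,4S,5S)-2-({[tert-butyl(dimethyl)silyl]oxy}methyl)-4-hydroxy-5-(propan-2-yl)hex-2-enedial (open-chain tautomer of 6; not isolated) | O=C[C@@H](C(C)C)[C@@H](O)/C=C(/CO[Si](C)(C)C(C)(C)C)C=O | intermediate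
6 | (2S)-2-[(2S)-4-({[tert-butyl(dimethyl)silyl]oxy}methyl)-5-hydroxy-2,5-dihydrofuran-2-yl]-3-methylbutanal (lactol; both anomers) | O=C[C@@H](C(C)C)[C@H]1OC(O)C(CO[Si](C)(C)C(C)(C)C)=C1 | intermediate
7 | (1S,2R,3S,4S)-6-({[tert-butyl(dimethyl)silyl]oxy}methyl)-3-(propan-2-yl)cyclohex-5-ene-1,2,4-triol | O[C@H]1C=C(CO[Si](C)(C)C(C)(C)C)[C@H](O)[C@H](O)[C@H]1C(C)C | intermediate
8 | 4,5-O-dibutylstannylene acetal of 7 (2,2-dibutyl-1,3,2-dioxastannolane across O4 and O5; O1–H free; not isolated) | O[C@H]1C=C(CO[Si](C)(C)C(C)(C)C)[C@@H]2O[Sn](CCCC)(CCCC)O[C@@H]2[C@H]1C(C)C | intermediate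
9 | (1R,2S,5S,6S)-3-({[tert-butyl(dimethyl)silyl]oxy}methyl)-2,5-dihydroxy-6-(propan-2-yl)cyclohex-3-en-1-yl acetate | O[C@H]1C=C(CO[Si](C)(C)C(C)(C)C)[C@H](O)[C@H](OC(C)=O)[C@H]1C(C)C | intermediate
10 | (1S,4S,5R,6S)-5-(acetyloxy)-3-({[tert-butyl(dimethyl)silyl]oxy}methyl)-6-(propan-2-yl)cyclohex-2-ene-1,4-diyl bis[(2E)-2-methylbut-2-enoate] | C/C=C(\C)C(=O)O[C@H]1C=C(CO[Si](C)(C)C(C)(C)C)[C@H](OC(=O)/C(C)=C/C)[C@H](OC(C)=O)[C@H]1C(C)C | intermediate
11 | (1S,4S,5R,6S)-5-(acetyloxy)-3-(hydroxymethyl)-6-(propan-2-yl)cyclohex-2-ene-1,4-diyl bis[(2E)-2-methylbut-2-enoate] | C/C=C(\C)C(=O)O[C@H]1C=C(CO)[C@H](OC(=O)/C(C)=C/C)[C@H](OC(C)=O)[C@H]1C(C)C | target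

## Step count and risk

Total steps: 7. Longest linear sequence: 7 steps (1 → 11); isovaleraldehyde 4 enters in step 3.

The three steps most likely to fail are, in order of risk, step 4, step 3 and step 5.

Step 4 (pinacol closure on the lactol). The lactol may open too slowly. Trivalent samarium alkoxides may divert 6 into a Tishchenko-type redox to a butenolide and a primary alcohol. Chelation of O1–H to samarium could deliver the all-cis triol. The fallback sets out from 6 and comes back at 7; it keeps the ketyl coupling but runs it on an acyclic, O1-silylated dialdehyde. NaBH4 with CeCl3·7H2O (MeOH, −20 °C) reduces the lactol and the aldehyde of 6 to the acyclic triol F5. Et3SiCl and imidazole (DMF) give the tris(triethylsilyl) ether F6. Swern oxidation (oxalyl chloride, DMSO, CH2Cl2, −78 → −30 °C, then Et3N) converts the two primary triethylsilyl ethers directly into aldehydes and leaves the secondary one and the TBS ether, giving the O1-triethylsilyl dialdehyde F7. SmI2 (THF, −78 °C) closes it to the O1-triethylsilyl cis-diol F8; the bulky pseudoaxial silyl ether blocks the upper face and cannot chelate. Pyridinium p-toluenesulfonate in MeOH (0 °C) removes the triethylsilyl group and returns 7.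

Step 3 (aminocatalytic aldol on a cis-enedial). The amine catalyst may add to the enedial, the more hindered aldehyde may compete, and traces of acid can dehydrate lactol 6 to a furan. The fallback sets out from 3 and comes back at 7; it uses a metal-enolate anti-aldol that silylates O1 in the same operation, so no lactol can form. Commercial (R)-4-benzyl-3-(3-methylbutanoyl)oxazolidin-2-one, MgCl2 (20 mol%), Et3N and Me3SiCl in EtOAc (soft enolisation, anti-selective through a chelated boat transition state) add to the C1 aldehyde of 3 to give the O1-trimethylsilyl anti-aldol imide F1. In the magnesium-chelated Z-enolate the (R)-benzyl group shields one face, in the same sense as in chelate-controlled alkylation with this auxiliary, so the aldehyde enters to give the 2S centre and the boat transition state gives the anti 3S carbinol. LiBH4 (Et2O, 1 equiv MeOH, 0 °C, pH 7 work-up) reduces imide and enal to the O1-trimethylsilyl diol F2. Dess–Martin periodinane with NaHCO3 (CH2Cl2) gives the acyclic O1-trimethylsilyl dialdehyde F3. SmI2 (THF, −78 °C) closes it to the O1-trimethylsilyl cis-diol F4, and the citric acid work-up cleaves the silyl ether to rejoin the route at 7.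

Step 5 (one acetate among three hydroxyls). The stannylene may not discriminate cleanly against O1–H, and the cis 5-acetate can migrate to O4 during step 6. The fallback sets out from 7 and comes back at 10; it differentiates the hydroxyls by protection instead of by reagent control. PhB(OH)2 (toluene, MgSO4, rt) ties up the cis-diol as the 4,5-O-phenylboronate F9. Tigloyl chloride, pyridine and 4-(dimethylamino)pyridine acylate the only free hydroxyl to give the 1-O-tigloyl phenylboronate F10. Transesterification with pinacol (CH2Cl2, rt) frees the 1-O-tigloyl cis-diol F11. Ac2O in pyridine at −20 °C acetylates the equatorial O5–H of this simpler diol to give the 1-O-tigloyl 5-acetate F12. Tigloylation of the remaining pseudoaxial O4–H as in step 6 gives 10.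

## Further compounds

F1 | step 3 | (R)-4-benzyl-3-[(2S,3S,4Z)-5-({[tert-butyl(dimethyl)silyl]oxy}methyl)-6-oxo-2-(propan-2-yl)-3-(trimethylsilyloxy)hex-4-enoyl]oxazolidin-2-one (O1-trimethylsilyl anti-aldol imide) | O=C1OC[C@@H](Cc2ccccc2)N1C(=O)[C@@H](C(C)C)[C@@H](O[Si](C)(C)C)/C=C(/CO[Si](C)(C)C(C)(C)C)C=O
F2 | step 3 | O1-trimethylsilyl diol (acyclic; C4 and C5 as CH2OH, C6 iPr, C7 as CH2OTBS, C4 cis to C1 on C2=C3) | OC[C@@H](C(C)C)[C@@H](O[Si](C)(C)C)/C=C(/CO[Si](C)(C)C(C)(C)C)CO
F3 | step 3 | O1-trimethylsilyl dialdehyde (O-trimethylsilyl ether of 5) | O=C[C@@H](C(C)C)[C@@H](O[Si](C)(C)C)/C=C(/CO[Si](C)(C)C(C)(C)C)C=O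
F4 | step 3 | O1-trimethylsilyl cis-diol (1-O-trimethylsilyl ether of 7) | C[Si](C)(C)O[C@H]1C=C(CO[Si](C)(C)C(C)(C)C)[C@H](O)[C@H](O)[C@H]1C(C)C
F5 | step 4 | acyclic triol (C4 and C5 as CH2OH, O1–H free, C7 as CH2OTBS) | OC[C@@H](C(C)C)[C@@H](O)/C=C(/CO[Si](C)(C)C(C)(C)C)CO
F6 | step 4 | tris(triethylsilyl) ether of F5 | CC[Si](CC)(CC)OC[C@@H](C(C)C)[C@@H](O[Si](CC)(CC)CC)/C=C(/CO[Si](C)(C)C(C)(C)C)CO[Si](CC)(CC)CC
F7 | step 4 | O1-triethylsilyl dialdehyde (O-triethylsilyl ether of 5) | O=C[C@@H](C(C)C)[C@@H](O[Si](CC)(CC)CC)/C=C(/CO[Si](C)(C)C(C)(C)C)C=O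
F8 | step 4 | O1-triethylsilyl cis-diol (1-O-triethylsilyl ether of 7) | CC[Si](CC)(CC)O[C@H]1C=C(CO[Si](C)(C)C(C)(C)C)[C@H](O)[C@H](O)[C@H]1C(C)C
F9 | step 5 | 4,5-O-phenylboronate of 7 (2-phenyl-1,3,2-dioxaborolane across O4 and O5; O1–H free) | O[C@H]1C=C(CO[Si](C)(C)C(C)(C)C)[C@@H]2OB(c3ccccc3)O[C@@H]2[C@H]1C(C)C
F10 | step 5 | 1-O-tigloyl 4,5-O-phenylboronate | C/C=C(\C)C(=O)O[C@H]1C=C(CO[Si](C)(C)C(C)(C)C)[C@@H]2OB(c3ccccc3)O[C@@H]2[C@H]1C(C)C
F11 | step 5 | 1-O-tigloyl cis-4,5-diol | C/C=C(\C)C(=O)O[C@H]1C=C(CO[Si](C)(C)C(C)(C)C)[C@H](O)[C@H](O)[C@H]1C(C)C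
F12 | step 5 | 1-O-tigloyl 5-O-acetyl 4-hydroxy compound | C/C=C(\C)C(=O)O[C@H]1C=C(CO[Si](C)(C)C(C)(C)C)[C@H](O)[C@H](OC(C)=O)[C@H]1C(C)C
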